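**Retrosynthetic overview**
1. Target ⇐ saponification of an enol δ-lactone ⇐ prenyl group by cross-metathesis of a crotyl group ⇐ dearomative Claisen rearrangement of an aromatic (R)-but-3-en-2-yl ether, which makes the quaternary ring carbon by 1,3-chirality transfer.
2. Aromatic precursor ⇐ pyranone closure (aldehyde onto the one free ring CH, then oxidation) ⇐ phenol lactone ⇐ ring expansion of a 3-alkoxycyclobut-2-enone (four of the six carbons of carbocycle A) by a siloxyalkyne (the other two).
3. Enabling feature: ring A carries oxygen on alternate carbons (the two C=O carbons and the pyran-O carbon) and carbon groups on the other three. The C=O carbon between the quaternary carbon and the CH(Ph)-bearing carbon is the cyclobutenone C=O, the CH(Ph)-bearing carbon is the ketene α-carbon, the pyran-O carbon is the ynol-ether carbon, and the quaternary carbon plus the other C=O carbon are the C≡C–OSi unit. The phenol oxygen born from the cyclobutenone C=O is placed for six-membered lactone closure on the ester.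
4. Ring order: cyclobutenone → ring A (aromatic) with the lactone → pyranone ring → dearomatisation of ring A → lactone opened.
5. Stereocentres: side-chain CH by rhodium-catalysed 1,4-addition, benzylic CH by anhydride desymmetrisation, the CHMe–CHMe pair from ethyl (S)-3-hydroxybutanoate, quaternary C from (S)-but-3-en-2-ol.

Key step: step 11

Remark: the target is an enolised cyclic β-triketone drawn as one tautomer; the last step gives that compound whichever tautomer is written. CIP descriptors in the names can change between intermediates although the spatial arrangement is unchanged.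

**Step 1**
Reactants: 1 2-methylhexa-1,5-diene; 2 ethyl acrylate
Product: 3 ethyl (2E)-6-methylhepta-2,6-dienoate
Conditions: second-generation Hoveyda–Grubbs catalyst (2 mol %), 2 (3 equiv), CH2Cl2, 40 °C
Reagents that add atoms: none
Why: Olefin cross-metathesis of the monosubstituted alkene with the acrylate should be fast and E-selective, while the 1,1-disubstituted alkene is too hindered to compete.

**Step 2**
Reactants: 3 ethyl (2E)-6-methylhepta-2,6-dienoate; 4 (2-methylprop-1-en-1-yl)boronic acid
Product: 5 ethyl (3R)-6-methyl-3-(2-methylprop-1-en-1-yl)hept-6-enoate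
Conditions: Rh(acac)(C2H4)2 (3 mol %), (S)-BINAP (3.3 mol %), 4 (3 equiv), dioxane/H2O 10:1, 100 °C
Reagents that add atoms: none
Why: Rhodium-catalysed asymmetric 1,4-addition (Hayashi–Miyaura reaction) of the alkenylboronic acid to the (E)-enoate sets the side-chain stereocentre under ligand control; the (S) ligand is written from the accepted facial model for (E)-enoates, and its antipode is to be used if correlation shows the opposite sense.

**Step 3**
Reactants: 5 ethyl (3R)-6-methyl-3-(2-methylprop-1-en-1-yl)hept-6-enoate
Product: 7 triisopropyl{[(4R)-7-methyl-4-(2-methylprop-1-en-1-yl)oct-7-en-1-yn-1-yl]oxy}silane, via lithium ynolate 6 (not isolated)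
Conditions: CH2Br2 (2.2 equiv), lithium 2,2,6,6-tetramethylpiperidide (2 equiv), THF, −78 °C; LiN(SiMe3)2; n-BuLi, −78 → 25 °C; then iPr3SiCl, 0 °C
Reagents that add atoms: dibromomethane (BrCBr); chlorotriisopropylsilane (CC(C)[Si](Cl)(C(C)C)C(C)C)
Why: Kowalski ester homologation stopped at the ynolate: LiCHBr2 adds to the ester, enolisation, Br–Li exchange and 1,2-shift of the alkyl group give the lithium ynolate, which the bulky chlorosilane silylates on oxygen; the β-stereocentre is not touched.

**Step 4**
Reactants: 8 3-phenylglutaric anhydride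
Product: 9 (3R)-5-methoxy-5-oxo-3-phenylpentanoic acid
Conditions: MeOH (10 equiv), quinine-derived sulfonamide organocatalyst (10 mol %), methyl tert-butyl ether, 25 °C
Reagents that add atoms: methanol (CO)
Why: Enantioselective methanolysis (desymmetrisation) of the meso anhydride by a bifunctional cinchona catalyst sets the benzylic stereocentre; the quinidine-derived pseudo-enantiomer is to be used if the other hand results, and the half-ester can be upgraded by salt crystallisation.

**Step 5**
Reactants: 9 (3R)-5-methoxy-5-oxo-3-phenylpentanoic acid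
Product: 10 methyl (3S)-5-chloro-5-oxo-3-phenylpentanoate
Conditions: (COCl)2, DMF (cat.), CH2Cl2, 0 → 25 °C
Reagents that add atoms: oxalyl chloride (O=C(Cl)C(=O)Cl)
Why: Standard acid chloride formation through the Vilsmeier-type chloroiminium species; the β-stereocentre cannot epimerise (the descriptor changes by CIP priority only).

**Step 6**
Reactants: 11 ethyl (3S)-3-hydroxybutanoate
Product: 12 ethyl (2S,3S)-3-hydroxy-2-methylbutanoate
Conditions: LiN(iPr)2 (2.2 equiv), THF, −50 → −20 °C; MeI, −78 → −20 °C
Reagents that add atoms: iodomethane (CI)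
Why: Fráter–Seebach alkylation: the chelated alkoxide–enolate dianion should be methylated anti to the C3 methyl group, giving the anti (2S,3S) ester.

**Step 7**
Reactants: 12 ethyl (2S,3S)-3-hydroxy-2-methylbutanoate
Product: 13 (2R,3S)-2-methylbutane-1,3-diol
Conditions: LiAlH4, THF, 0 °C
Reagents that add atoms: none
Why: Hydride reduction of the ester to the primary alcohol affects no stereocentre.

**Step 8**
Reactants: 13 (2R,3S)-2-methylbutane-1,3-diol
Product: 14 (2S,3R)-3-methyl-4-(triphenylmethoxy)butan-2-ol
Conditions: Ph3CCl, Et3N, DMAP (cat.), CH2Cl2, 0 → 25 °C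
Reagents that add atoms: chlorotriphenylmethane (ClC(c1ccccc1)(c1ccccc1)c1ccccc1)
Why: Tritylation is selective for the primary hydroxyl, and a trityl ether, unlike a silyl ether, cannot migrate to the secondary alkoxide formed in step 9.

**Step 9**
Reactants: 14 (2S,3R)-3-methyl-4-(triphenylmethoxy)butan-2-ol
Product: 16 [(2R,3S)-3-(ethynyloxy)-2-methylbutoxy]triphenylmethane, via dichlorovinyl ether 15 (not isolated)
Conditions: KH, THF, 0 °C; Cl2C=CHCl, −50 → 25 °C; then n-BuLi (2.5 equiv), −78 → −40 °C; MeOH
Reagents that add atoms: trichloroethylene (ClC=C(Cl)Cl)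
Why: Alkoxide addition–elimination on trichloroethylene gives the (E)-1,2-dichlorovinyl ether, and dehydrochlorination, Cl–Li exchange and protonation give the terminal ynol ether (established ynol ether synthesis for secondary alcohols); the carbinol C–O bond is never broken, so its configuration is retained.

**Step 10**
Reactants: 10 methyl (3S)-5-chloro-5-oxo-3-phenylpentanoate; 16 [(2R,3S)-3-(ethynyloxy)-2-methylbutoxy]triphenylmethane
Product: 18 methyl (3S)-3-[2-{[(2S,3R)-3-methyl-4-(triphenylmethoxy)butan-2-yl]oxy}-4-oxocyclobut-2-en-1-yl]-3-phenylpropanoate (both epimers at the ring CH), via ketene 17 (not isolated)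
Conditions: 10 (1.3 equiv), Et3N (slow addition), CH2Cl2, 0 → 25 °C
Reagents that add atoms: none
Why: Dehydrochlorination gives the aldoketene, which the electron-rich ynol ether traps in a regioselective [2+2] cycloaddition (ketene C=O carbon to the unsubstituted alkyne carbon) to give the 3-alkoxycyclobutenone; the new ring stereocentre is irrelevant because it becomes sp2 in step 11.

**Step 11**
Reactants: 18 cyclobutenone from step 10; 7 triisopropyl{[(4R)-7-methyl-4-(2-methylprop-1-en-1-yl)oct-7-en-1-yn-1-yl]oxy}silane
Product: 24 (4R)-5-{[(2S,3R)-3-methyl-4-(triphenylmethoxy)butan-2-yl]oxy}-8-[(2R)-5-methyl-2-(2-methylprop-1-en-1-yl)hex-5-en-1-yl]-4-phenyl-7-[(triisopropylsilyl)oxy]-3,4-dihydro-2H-chromen-2-one, via vinylketene 19 (not isolated), via 4-vinylcyclobutenone 20 (not isolated), via dienylketene 21 (not isolated), via cyclohexadienone 22 (not isolated), via phenol ester 23 (not isolated)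
Conditions: 7 (1.3 equiv), toluene (0.1 M), 100 °C, sealed under Ar; then DBU (10 mol %), 5 Å molecular sieves, 80 °C
Reagents that add atoms: none
Why: Heating opens cyclobutenone 18 by 4π electrocyclic ring opening to vinylketene 19, which adds siloxyalkyne 7 in a regioselective [2+2] cycloaddition to give 4-vinylcyclobutenone 20; a second 4π opening gives dienylketene 21, 6π electrocyclisation gives cyclohexadienone 22 and tautomerisation gives phenol 23, so the four-membered ring is expanded by the two alkyne carbons (Danheiser benzannulation; closest known case: 3-oxycyclobutenones with siloxyalkynes giving resorcinol and phloroglucinol ethers). Ring A is closed by the thermal disrotatory 6π electrocyclisation of the dienylketene, and the lactone by 6-exo-trig acyl substitution of the new phenol on the methyl ester, driven by removal of MeOH. No stereocentre is created: the side-chain CH, the benzylic CH and the CHMe–CHMe pair are remote from the reacting carbons and are carried through, and the cyclobutenone ring stereocentre is destroyed. The selectivity needed is regiochemical, and it is secured by the polarity match of ketene (electrophilic at the C=O carbon) and ynol ether (nucleophilic at the carbon remote from oxygen) in both [2+2] events, which fixes the 1,3,5-oxygen pattern and places the C10 chain, the free CH and the phenylpropanoate on alternate carbons. Because the phenol oxygen arises from the cyclobutenone carbonyl next to the ketene α-carbon, it is the only free oxygen and the one positioned to lactonise, so all three ring oxygens leave this step differentiated.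

**Step 12**
Reactants: 24 lactone from step 11
Product: 25 the primary alcohol (trityl removed; 5-{[(2S,3R)-4-hydroxy-3-methylbutan-2-yl]oxy} analogue of 24)
Conditions: AcOH/H2O/THF (4:1:1), 40 °C
Reagents that add atoms: none
Why: Acid-catalysed detritylation in dilute aqueous acetic acid should leave the aryl silyl ether, the lactone and the alkenes untouched.

**Step 13**
Reactants: 25 primary alcohol
Product: 26 the aldehyde ((2S,3S)-2-methyl-3-(aryloxy)butanal side chain on the core of 24)
Conditions: Dess–Martin periodinane, pyridine, CH2Cl2, 0 → 25 °C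
Reagents that add atoms: none
Why: Dess–Martin oxidation of the primary alcohol under buffered conditions; the electron-rich ring has no free hydroxyl, and any epimerisation α to the aldehyde is corrected in step 15.

**Step 14**
Reactants: 26 aldehyde
Product: 27 the tricyclic chromanol (pyran ring closed on the free ring CH; both carbinol epimers)
Conditions: ZnCl2 (1.5 equiv), CH2Cl2 (0.01 M), −20 → 0 °C
Reagents that add atoms: none
Why: Intramolecular Friedel–Crafts hydroxyalkylation at the only unsubstituted carbon of ring A, which is flanked by two oxygens, closes the six-membered pyran ring; the new carbinol stereocentre is removed in step 15.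

**Step 15**
Reactants: 27 chromanol
Product: 28 the tricyclic (2S,3S)-2,3-dimethylchroman-4-one fused to the (4R)-4-phenyldihydrocoumarin, with the silyl ether between ketone and C10 chain
Conditions: Dess–Martin periodinane, pyridine, CH2Cl2, 0 °C; then Et3N (cat.), 25 °C
Reagents that add atoms: none
Why: Dess–Martin oxidation of the benzylic alcohol gives the chromanone, and base equilibration of the centre α to the ketone should settle the thermodynamically preferred trans (2S,3S) arrangement relative to the fixed O-bearing stereocentre.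

**Step 16**
Reactants: 28 silylated chromanone lactone
Product: 29 the free phenol (OH between the chromanone C=O and the C10-bearing carbon)
Conditions: Bu4NF/AcOH (1:1, 1.2 equiv), THF, 0 °C
Reagents that add atoms: none
Why: Fluoride cleavage of the aryl silyl ether, buffered so that the lactone and the base-sensitive chromanone survive.

**Step 17**
Reactants: 29 phenol; 30 (2S)-but-3-en-2-ol
Product: 31 the aryl (2R)-but-3-en-2-yl ether of 29
Conditions: 30 (1.5 equiv), PPh3, DIAD, THF, 0 → 25 °C
Reagents that add atoms: none
Why: Mitsunobu etherification of the acidic chelated phenol should proceed with inversion at the allylic carbinol carbon to give the (R) ether, the only free hydroxyl being the one ortho to the carbon that must become quaternary.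

**Step 18**
Reactants: 31 aryl (2R)-but-3-en-2-yl ether
Product: 32 the dearomatised enol lactone with an (E)-but-2-enyl group on the quaternary carbon (spatial arrangement of the target)
Conditions: toluene (degassed), 110 °C, sealed tube
Reagents that add atoms: none
Why: Aromatic Claisen rearrangement: the [3,3] shift can only end on the C10-bearing ortho carbon (the other ortho carbon carries the ring-fused acyl), and a chair transition state with pseudo-equatorial methyl should transfer the (R) carbinol chirality to the quaternary carbon while forming the (E)-alkene; the product cannot rearomatise.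

**Step 19**
Reactants: 32 crotyl enol lactone
Product: 33 the prenyl enol lactone
Conditions: second-generation Hoveyda–Grubbs catalyst (5 mol %), 2-methylbut-2-ene/CH2Cl2 (1:1), 25 °C
Reagents that add atoms: 2-methylbut-2-ene (CC=C(C)C)
Why: Olefin cross-metathesis should convert the 1,2-disubstituted crotyl alkene to the prenyl group, since the trisubstituted and 1,1-disubstituted alkenes of the C10 chain react far more slowly.

**Step 20**
Reactants: 33 prenyl enol lactone
Product: 34 the target, CNP0155375.2
Conditions: LiOH (3 equiv), THF/H2O (3:1), 0 °C; then 1 M HCl to pH 3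
Reagents that add atoms: lithium hydroxide ([Li+].[OH-])
Why: Saponification of the enol lactone (an activated ester) frees the carboxylic acid and the ring oxygen, which tautomerises to the enolised triketone; the quaternary carbon cannot epimerise and the α-methyl centre is already in its thermodynamic trans position.

**Compound list**
1 | 2-methylhexa-1,5-diene | C=C(C)CCC=C | starting material
2 | ethyl acrylate | C=CC(=O)OCC | starting material
3 | ethyl (2E)-6-methylhepta-2,6-dienoate | C=C(C)CC/C=C/C(=O)OCC | intermediate
4 | (2-methylprop-1-en-1-yl)boronic acid | CC(C)=CB(O)O | starting material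
5 | ethyl (3R)-6-methyl-3-(2-methylprop-1-en-1-yl)hept-6-enoate | CCOC(=O)C[C@@H](CCC(C)=C)C=C(C)C | intermediate
6 | lithium (4R)-7-methyl-4-(2-methylprop-1-en-1-yl)oct-7-en-1-yn-1-olate | [Li+].[O-]C#CC[C@@H](CCC(C)=C)C=C(C)C | intermediate
7 | triisopropyl{[(4R)-7-methyl-4-(2-methylprop-1-en-1-yl)oct-7-en-1-yn-1-yl]oxy}silane | CC(C)[Si](C(C)C)(C(C)C)OC#CC[C@@H](CCC(C)=C)C=C(C)C | intermediate
8 | 3-phenylglutaric anhydride | O=C1CC(c2ccccc2)CC(=O)O1 | starting material
9 | (3R)-5-methoxy-5-oxo-3-phenylpentanoic acid | OC(=O)C[C@H](CC(=O)OC)c1ccccc1 | intermediate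
10 | methyl (3S)-5-chloro-5-oxo-3-phenylpentanoate | ClC(=O)C[C@H](CC(=O)OC)c1ccccc1 | intermediate
11 | ethyl (3S)-3-hydroxybutanoate | CCOC(=O)C[C@H](C)O | starting material
12 | ethyl (2S,3S)-3-hydroxy-2-methylbutanoate | CCOC(=O)[C@@H](C)[C@H](C)O | intermediate
13 | (2R,3S)-2-methylbutane-1,3-diol | O[C@@H](C)[C@H](C)CO | intermediate
14 | (2S,3R)-3-methyl-4-(triphenylmethoxy)butan-2-ol | O[C@@H](C)[C@H](C)COC(c1ccccc1)(c1ccccc1)c1ccccc1 | intermediate
15 | [(2R,3S)-3-{[(E)-1,2-dichloroethenyl]oxy}-2-methylbutoxy]triphenylmethane | Cl/C=C(/Cl)O[C@@H](C)[C@H](C)COC(c1ccccc1)(c1ccccc1)c1ccccc1 | intermediate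
16 | [(2R,3S)-3-(ethynyloxy)-2-methylbutoxy]triphenylmethane | C#CO[C@@H](C)[C@H](C)COC(c1ccccc1)(c1ccccc1)c1ccccc1 | intermediate
17 | methyl (3S)-5-oxo-3-phenylpent-4-enoate (ketene) | O=C=C[C@H](CC(=O)OC)c1ccccc1 | intermediate
18 | methyl (3S)-3-[2-{[(2S,3R)-3-methyl-4-(triphenylmethoxy)butan-2-yl]oxy}-4-oxocyclobut-2-en-1-yl]-3-phenylpropanoate | O=C1C=C(O[C@@H](C)[C@H](C)COC(c2ccccc2)(c2ccccc2)c2ccccc2)C1[C@H](CC(=O)OC)c1ccccc1 | intermediate
19 | vinylketene from ring opening of 18 | O=C=C/C(O[C@@H](C)[C@H](C)COC(c1ccccc1)(c1ccccc1)c1ccccc1)=C/[C@H](CC(=O)OC)c1ccccc1 | intermediate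
20 | 4-vinylcyclobutenone ([2+2] adduct of 19 and 7) | O=C1C(C[C@@H](CCC(C)=C)C=C(C)C)=C(O[Si](C(C)C)(C(C)C)C(C)C)C1/C(O[C@@H](C)[C@H](C)COC(c1ccccc1)(c1ccccc1)c1ccccc1)=C/[C@H](CC(=O)OC)c1ccccc1 | intermediate
21 | dienylketene from ring opening of 20 | O=C=C(C[C@@H](CCC(C)=C)C=C(C)C)/C(O[Si](C(C)C)(C(C)C)C(C)C)=C\C(O[C@@H](C)[C@H](C)COC(c1ccccc1)(c1ccccc1)c1ccccc1)=C\[C@H](CC(=O)OC)c1ccccc1 | intermediate
22 | cyclohexa-2,4-dienone from 6π closure of 21 | O=C1C(C[C@@H](CCC(C)=C)C=C(C)C)=C(O[Si](C(C)C)(C(C)C)C(C)C)C=C(O[C@@H](C)[C@H](C)COC(c2ccccc2)(c2ccccc2)c2ccccc2)C1[C@H](CC(=O)OC)c1ccccc1 | intermediate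
23 | phenol methyl ester (tautomer of 22) | Oc1c(C[C@@H](CCC(C)=C)C=C(C)C)c(O[Si](C(C)C)(C(C)C)C(C)C)cc(O[C@@H](C)[C@H](C)COC(c2ccccc2)(c2ccccc2)c2ccccc2)c1[C@H](CC(=O)OC)c1ccccc1 | intermediate
24 | (4R)-5-{[(2S,3R)-3-methyl-4-(triphenylmethoxy)butan-2-yl]oxy}-8-[(2R)-5-methyl-2-(2-methylprop-1-en-1-yl)hex-5-en-1-yl]-4-phenyl-7-[(triisopropylsilyl)oxy]-3,4-dihydro-2H-chromen-2-one | O=C1C[C@H](c2ccccc2)c2c(O[C@@H](C)[C@H](C)COC(c3ccccc3)(c3ccccc3)c3ccccc3)cc(O[Si](C(C)C)(C(C)C)C(C)C)c(C[C@@H](CCC(C)=C)C=C(C)C)c2O1 | intermediate
25 | primary alcohol (detritylated 24) | O=C1C[C@H](c2ccccc2)c2c(O[C@@H](C)[C@H](C)CO)cc(O[Si](C(C)C)(C(C)C)C(C)C)c(C[C@@H](CCC(C)=C)C=C(C)C)c2O1 | intermediate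
26 | aldehyde from 25 | O=C1C[C@H](c2ccccc2)c2c(O[C@@H](C)[C@H](C)C=O)cc(O[Si](C(C)C)(C(C)C)C(C)C)c(C[C@@H](CCC(C)=C)C=C(C)C)c2O1 | intermediate
27 | tricyclic chromanol | O=C1C[C@H](c2ccccc2)c2c3O[C@@H](C)[C@H](C)C(O)c3c(O[Si](C(C)C)(C(C)C)C(C)C)c(C[C@@H](CCC(C)=C)C=C(C)C)c2O1 | intermediate
28 | tricyclic (2S,3S)-2,3-dimethylchromanone lactone, silyl ether | O=C1C[C@H](c2ccccc2)c2c3O[C@@H](C)[C@H](C)C(=O)c3c(O[Si](C(C)C)(C(C)C)C(C)C)c(C[C@@H](CCC(C)=C)C=C(C)C)c2O1 | intermediate
29 | tricyclic chromanone lactone, free phenol | O=C1C[C@H](c2ccccc2)c2c3O[C@@H](C)[C@H](C)C(=O)c3c(O)c(C[C@@H](CCC(C)=C)C=C(C)C)c2O1 | intermediate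
30 | (2S)-but-3-en-2-ol | C=C[C@H](C)O | starting material
31 | aryl (2R)-but-3-en-2-yl ether of 29 | O=C1C[C@H](c2ccccc2)c2c3O[C@@H](C)[C@H](C)C(=O)c3c(O[C@H](C)C=C)c(C[C@@H](CCC(C)=C)C=C(C)C)c2O1 | intermediate
32 | dearomatised enol lactone with (E)-but-2-enyl on the quaternary carbon | C=C(C)CC[C@@H](C=C(C)C)C[C@@]1(C/C=C/C)C(=O)C2=C(O[C@@H](C)[C@H](C)C2=O)C3=C1OC(=O)C[C@@H]3c1ccccc1 | intermediate
33 | dearomatised enol lactone with prenyl on the quaternary carbon | C=C(C)CC[C@@H](C=C(C)C)C[C@@]1(CC=C(C)C)C(=O)C2=C(O[C@@H](C)[C@H](C)C2=O)C3=C1OC(=O)C[C@@H]3c1ccccc1 | intermediate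
34 | CNP0155375.2 | C=C(C)CC[C@@H](C=C(C)C)C[C@@]1(CC=C(C)C)C(=O)C2=C(O)[C@@H](C)[C@H](C)OC2=C([C@H](CC(=O)O)c2ccccc2)C1=O | target

**Step count and risks**
Total steps: 20. Longest linear sequence: 15 steps (steps 6–20, from ethyl (S)-3-hydroxybutanoate); steps 1–3 and 4–5 are side branches that join at steps 11 and 10.

Most likely to fail:

1. Step 18. Chirality transfer may erode through a boat or axial-methyl transition state, or the allylic ether may ionise or eliminate at the temperature needed, giving poor facial selectivity at the quaternary carbon. The fallback sets out from 29 and replaces the sigmatropic step by ligand-controlled allylation: acylation with allyl chloroformate and pyridine gives the allyl aryl carbonate F1; Pd2(dba)3 with the (R,R)-DACH-phenyl Trost ligand in toluene (ligand enantiomer fixed by screening) effects decarboxylative Tsuji–Trost C-allylation at the C10-bearing carbon to give the allyl dienone F2; cross-metathesis of F2 with 2-methylbut-2-ene under the conditions of step 19 returns to the route at 33.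

2. Step 11. The vinylketene may oligomerise, or the siloxyalkyne may rearrange to a silylketene before the cycloaddition, so that the thermal cascade stalls. The fallback sets out from 18 and 7 and replaces the pericyclic cascade by zerovalent-nickel catalysis (Ni(cod)2, 10 mol %, THF, 0 → 25 °C): oxidative addition into the acyl–C(sp3) bond of the cyclobutenone, alkyne insertion and reductive elimination, the known nickel-catalysed cyclobutenone–alkyne phenol synthesis, which still expands the four-membered ring by two carbons. Regiochemistry of insertion would have to be confirmed. It gives phenol 23, which is lactonised with DBU and sieves to return at 24; it makes no new compound (F0).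

3. Step 19. Metathesis may also occur at the 1,1-disubstituted alkene of the C10 chain (ethylidene exchange), or the catalyst may be sequestered by the dienone. The fallback sets out from 29 and delivers the prenyl group directly: copper-catalysed O-alkylation with 3-chloro-3-methylbut-1-yne (CuCl2 cat., DBU, MeCN, 0 °C) gives the 1,1-dimethylpropargyl ether F3; semihydrogenation (H2, Pd/CaCO3 poisoned with Pb(OAc)2, quinoline, EtOAc) gives the 1,1-dimethylallyl ether F4; heating F4 in toluene at 110 °C should give, by Claisen rearrangement, 33 together with its epimer at the quaternary carbon. Facial selectivity is then only substrate-controlled, so the epimers would be separated by chromatography before returning to the route at 33.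

**Further compounds**
F1 | step 18 | allyl carbonate of phenol 29 | O=C1C[C@H](c2ccccc2)c2c3O[C@@H](C)[C@H](C)C(=O)c3c(OC(=O)OCC=C)c(C[C@@H](CCC(C)=C)C=C(C)C)c2O1
F2 | step 18 | dearomatised enol lactone with allyl on the quaternary carbon | C=C(C)CC[C@@H](C=C(C)C)C[C@@]1(CC=C)C(=O)C2=C(O[C@@H](C)[C@H](C)C2=O)C3=C1OC(=O)C[C@@H]3c1ccccc1
F0 | step 11 | none | none
F3 | step 19 | 2-methylbut-3-yn-2-yl ether of phenol 29 | O=C1C[C@H](c2ccccc2)c2c3O[C@@H](C)[C@H](C)C(=O)c3c(OC(C)(C)C#C)c(C[C@@H](CCC(C)=C)C=C(C)C)c2O1
F4 | step 19 | 2-methylbut-3-en-2-yl ether of phenol 29 | O=C1C[C@H](c2ccccc2)c2c3O[C@@H](C)[C@H](C)C(=O)c3c(OC(C)(C)C=C)c(C[C@@H](CCC(C)=C)C=C(C)C)c2O1
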